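Cuts, in retrosynthetic order: (i) O1–C2 and C4–C4a of the dimethylpyran (ring B) give 3-methylbut-2-enal and the ring-B-free heterodimer 12. (ii) The two bonds at the bridge CH2 (to C6 of benzene ring A, to C3 of pyrone ring C) give acylphloroglucinol 4, pyrone 9 and a one-carbon iminium salt. (iii) Aryl–C(=O) gives phloroglucinol and (S)-2-methylbutanoyl chloride. (iv) Pyrone O1–C2 and C5–C6 give methyl 3-oxopentanoate and a propanoyl donor.
Forward: ring A is bought, ring C is closed in step 4, the halves are joined through CH2 in step 5, and ring B is closed last (step 6). Step 6 is a formal [3+3] annulation: Knoevenagel-type C–C bond formation, dehydration to an o-quinone methide, then oxa-6π electrocyclisation. It adds two bonds and five carbons without a protecting group or an external oxidant.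
Enabling feature: in 12, ring A is a masked cyclic 1,3-dicarbonyl with exactly one C–H left (future C4a), between two hydroxyls (future O1 and O5–H). The equally enal-reactive C3 of ring C is already capped by the bridge, so the enal can strike only once and only there.
The choice between the two flanking oxygens rests on the hydrogen-bond relay pyrone 4-OH···O7–H···O=C(acyl) plus O5–H···O=C2(pyrone), which leaves only the future O1 unengaged. It also rests on relief of strain around the α-branched acyl group.
Stereochemistry: the single (S)-centre is bought with (S)-2-methylbutanoic acid and passes only through base-free or buffered steps. No other stereocentre persists.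

Key step: step 6

Remark on the chemistry: the side-chain centre of the given SMILES is read as S. Compounds 8, 12 and 14–16 are drawn as one tautomer each. The C4 centre of 8 is enolisable and disappears in step 4.

Step 1
Reactants: 1 (S)-2-methylbutanoic acid
Product: 2 (S)-2-methylbutanoyl chloride
Conditions: (COCl)2 (1.2 equiv), DMF (cat.), CH2Cl2, 0 °C to rt; concentrate, use crude
Reagents that add atoms: oxalyl chloride, ClC(=O)C(=O)Cl
Why: Acid chloride formation through the catalytic chloroiminium (Vilsmeier-type) species runs at or below room temperature and without base, so no ketene can form and the (S)-centre of 1 should be retained.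

Step 2
Reactants: 2 (S)-2-methylbutanoyl chloride; 3 phloroglucinol (benzene-1,3,5-triol)
Product: 4 (S)-2-methyl-1-(2,4,6-trihydroxyphenyl)butan-1-one
Conditions: AlCl3 (3.5 equiv), CH2Cl2–PhNO2, 0 °C to rt; then ice/aq. HCl
Reagents that add atoms: none
Why: Friedel–Crafts C-acylation of the threefold activated, symmetric ring has only one kind of position to attack and should stop after one acyl group, because the product is held as a deactivated aluminium chelate, while the low temperature keeps the α-centre from enolising.

Step 3
Reactants: 5 methyl 3-oxopentanoate; 6 N-methoxy-N-methylpropanamide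
Product: 8 methyl 4-methyl-3,5-dioxoheptanoate, via dilithium dianion 7 (not isolated)
Conditions: LiN(iPr)2 (2.1 equiv), THF, −78 to 0 °C; then 6, −78 to 0 °C; aq. HCl quench
Reagents that add atoms: none
Why: In this γ-acylation of a β-keto ester dianion (Claisen-type acylation) the more basic terminal carbanion of 7 attacks the N-methoxy-N-methyl amide, and the chelated tetrahedral adduct survives until the quench, which prevents proton exchange and double addition.

Step 4
Reactants: 8 methyl 4-methyl-3,5-dioxoheptanoate
Product: 9 6-ethyl-4-hydroxy-5-methyl-2H-pyran-2-one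
Conditions: DBU (1.5 equiv), toluene, 110 °C; then 1 M HCl
Reagents that add atoms: none
Why: Base-induced enol lactonisation of a 3,5-dioxo ester (6-exo-trig attack of the C5 enolate oxygen on the ester carbonyl, loss of methanol) should give the aromatic 4-hydroxy-2-pyrone as the thermodynamic sink.

Step 5
Reactants: 9 6-ethyl-4-hydroxy-5-methyl-2H-pyran-2-one; 4 (S)-2-methyl-1-(2,4,6-trihydroxyphenyl)butan-1-one
Product: 12 6-ethyl-4-hydroxy-5-methyl-3-({2,4,6-trihydroxy-3-[(2S)-2-methylbutanoyl]phenyl}methyl)-2H-pyran-2-one, via Mannich base hydroiodide 10 (not isolated), via pyrone methide 11 (not isolated)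
Conditions: (a) 9, Me2N=CH2+ I− (1.0 equiv), MeCN, rt; (b) slow addition to 4 (2.5 equiv, surplus recovered), NaOAc (1.1 equiv), MeCN, 60 °C
Reagents that add atoms: dimethyl(methylidene)ammonium iodide, C=[N+](C)C.[I-]
Why: Mannich aminomethylation of pyrone C3, E1cB loss of dimethylamine to the methide 11 and Friedel–Crafts-type conjugate addition of 4 (the carbon variant of the Betti three-component coupling) should give the unsymmetrical bridge, because neither free formaldehyde nor free pyrone is present when 4 meets the electrophile, and slow addition to a surplus of 4 favours single alkylation at one of its two equivalent C–H positions.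

Step 6
Reactants: 12 6-ethyl-4-hydroxy-5-methyl-3-({2,4,6-trihydroxy-3-[(2S)-2-methylbutanoyl]phenyl}methyl)-2H-pyran-2-one; 13 3-methylbut-2-enal
Product: 16 3-({5,7-dihydroxy-2,2-dimethyl-8-[(2S)-2-methylbutanoyl]-2H-chromen-6-yl}methyl)-6-ethyl-4-hydroxy-5-methyl-2H-pyran-2-one (target), via allylic carbinol 14 (not isolated), via o-quinone methide 15 (not isolated)
Conditions: 13 (1.5 equiv), ethylenediammonium diacetate (20 mol %), THF, 65 °C
Reagents that add atoms: none
Why: Mechanism: ethylenediammonium diacetate converts 13 into its iminium ion, the only nucleophilic C–H carbon left in 12 (future C4a of ring A) adds to it (C4–C4a bond, adduct 14 after hydrolytic exchange), 1,4-elimination of water gives the vinylogous o-quinone methide 15, and 15 closes by thermal oxa-6π electrocyclisation (O1–C2 bond), which restores the aromaticity of ring A and makes the sequence irreversible at this temperature. The closest known reaction type is the ammonium-carboxylate-catalysed formal [3+3] chromene annulation (Knoevenagel condensation/electrocyclisation) of 3-alkylated acylphloroglucinols, resorcinols and cyclic 1,3-dicarbonyl compounds with 3-methylbut-2-enal. Ring B closes in a pericyclic mode, a disrotatory six-electron closure of the 1-oxatriene O1=C8a–C4a=C4–C3=C2, so the C–C bond is made first, the C–O bond last, and no ionic exo/endo cyclisation is involved. No lasting stereocentre is formed (C2 bears two methyl groups and the carbinol centre of 14 is erased in 15), and the near-neutral buffer should leave the (S)-centre beside the chelated aryl ketone untouched. Chemo- and site selectivity are secured by the substrate, because pyrone C3 is fully substituted by the bridge and ring A offers one C–H only, so neither a pyranopyranone nor a second annulation can arise. Regioselectivity between the two flanking oxygens is the critical demand: the tautomers of 15 should interconvert faster than they cyclise, and closure on the oxygen next to the acyl-bearing carbon should be favoured, since it keeps the relay pyrone 4-OH···O7–H···O=C(acyl) and the contact O5–H···O=C2(pyrone) intact and leaves the α-branched acyl group with one flanking hydroxyl only, whereas closure on the para oxygen would turn a hydroxyl of that network into an ether.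

Compound list
1 | (S)-2-methylbutanoic acid | CC[C@H](C)C(=O)O | starting material
2 | (S)-2-methylbutanoyl chloride | CC[C@H](C)C(=O)Cl | intermediate
3 | phloroglucinol (benzene-1,3,5-triol) | Oc1cc(O)cc(O)c1 | starting material
4 | (S)-2-methyl-1-(2,4,6-trihydroxyphenyl)butan-1-one | CC[C@H](C)C(=O)c1c(O)cc(O)cc1O | intermediate
5 | methyl 3-oxopentanoate | CCC(=O)CC(=O)OC | starting material
6 | N-methoxy-N-methylpropanamide | CCC(=O)N(C)OC | starting material
7 | dilithium 2,4-dianion of methyl 3-oxopentanoate (not isolated) | C[CH-]C(=O)[CH-]C(=O)OC.[Li+].[Li+] | intermediate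
8 | methyl 4-methyl-3,5-dioxoheptanoate (C4 enolisable, no defined configuration) | CCC(=O)C(C)C(=O)CC(=O)OC | intermediate
9 | 6-ethyl-4-hydroxy-5-methyl-2H-pyran-2-one | CCc1oc(=O)cc(O)c1C | intermediate
10 | 3-[(dimethylamino)methyl]-6-ethyl-4-hydroxy-5-methyl-2H-pyran-2-one hydroiodide (not isolated) | CCc1oc(=O)c(C[NH+](C)C)c(O)c1C.[I-] | intermediate
11 | 6-ethyl-5-methyl-3-methylidenepyran-2,4-dione (not isolated) | C=C1C(=O)OC(CC)=C(C)C1=O | intermediate
12 | 6-ethyl-4-hydroxy-5-methyl-3-({2,4,6-trihydroxy-3-[(2S)-2-methylbutanoyl]phenyl}methyl)-2H-pyran-2-one | CCc1oc(=O)c(Cc2c(O)cc(O)c(C(=O)[C@@H](C)CC)c2O)c(O)c1C | intermediate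
13 | 3-methylbut-2-enal | CC(C)=CC=O | starting material
14 | aldol-type adduct of 12 carrying a 1-hydroxy-3-methylbut-2-enyl group on the last free ring carbon (both carbinol epimers, not isolated) | CCc1oc(=O)c(Cc2c(O)c(C(O)C=C(C)C)c(O)c(C(=O)[C@@H](C)CC)c2O)c(O)c1C | intermediate
15 | (Z)-o-quinone methide: 6-(3-methylbut-2-enylidene)cyclohexa-2,4-dienone with C=O next to the acyl-bearing carbon (not isolated) | CC(C)=C/C=C1\C(=O)C(C(=O)[C@@H](C)CC)=C(O)C(Cc2c(O)c(C)c(CC)oc2=O)=C1O | intermediate
16 | 3-({5,7-dihydroxy-2,2-dimethyl-8-[(2S)-2-methylbutanoyl]-2H-chromen-6-yl}methyl)-6-ethyl-4-hydroxy-5-methyl-2H-pyran-2-one | CCc1oc(=O)c(Cc2c(O)c3c(c(C(=O)[C@@H](C)CC)c2O)OC(C)(C)C=C3)c(O)c1C | target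

Total step count: 6. Longest linear sequence: 4 steps (1 → 2 → 4 → 12 → 16, or 5 → 8 → 9 → 12 → 16).

Steps most likely to fail

Step 6. Part of the o-quinone methide may close on the other flanking oxygen (the one para to the acyl group). Long heating with the amine salt may also let the methylene bridge exchange by retro-Michael cleavage. The fallback replaces the hydrogen-bond bias by a blocking group; it sets out from 4 and returns at 16. The free, non-chelated para-hydroxyl of 4 is silylated selectively (tBuMe2SiCl 1.05 equiv, imidazole, DMF, 0 °C). This gives (S)-1-[4-(tert-butyldimethylsilyloxy)-2,6-dihydroxyphenyl]-2-methylbutan-1-one F1. A surplus of it is coupled with the Mannich base 10 under the conditions of step 5. The product is 3-({6-(tert-butyldimethylsilyloxy)-2,4-dihydroxy-3-[(2S)-2-methylbutanoyl]phenyl}methyl)-6-ethyl-4-hydroxy-5-methyl-2H-pyran-2-one F2. Annulation with 13 and ethylenediammonium diacetate can now close only on the one free hydroxyl beside the new C–C bond. It should give 3-({5-(tert-butyldimethylsilyloxy)-7-hydroxy-2,2-dimethyl-8-[(2S)-2-methylbutanoyl]-2H-chromen-6-yl}methyl)-6-ethyl-4-hydroxy-5-methyl-2H-pyran-2-one F3. Buffered desilylation (Bu4NF, AcOH, THF, 0 °C) then gives 16.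

Step 5. A second alkylation may occur at the remaining ring position of 12. Retro-Mannich release of free pyrone may also capture the methide and form the symmetrical dimer. The fallback reverses the order of the two ring-A substitutions, so that the coupling partner has one reactive position only; it sets out from 4 and returns at 16. Compound 4 is annulated first with 13 (1.0 equiv, ethylenediammonium diacetate, THF, 65 °C). This gives (S)-1-(5,7-dihydroxy-2,2-dimethyl-2H-chromen-8-yl)-2-methylbutan-1-one F4, which is separated from its 6-acyl isomer by chromatography. Its C6–H is the only nucleophilic carbon left, so it can be coupled 1:1 with 10 (NaOAc, MeCN, 60 °C) to give 16 directly.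

Step 2. Enantiopurity may erode through reversible ketene or enol formation at the acylium/aluminium-chelate stage, and over-acylation is possible. The fallback makes the aryl–acyl bond by addition of an aryllithium to a non-enolising acyl donor; it sets out from 1 and 3 and returns at 4. Compound 3 is converted (MeOCH2Cl, iPr2NEt, CH2Cl2) into 1,3,5-tris(methoxymethoxy)benzene F5. Compound 1 is converted (1,1'-carbonyldiimidazole, then MeNH(OMe)·HCl, CH2Cl2) into (S)-N-methoxy-N,2-dimethylbutanamide F6. Directed ortho-lithiation of the tris-ether (n-BuLi, THF, 0 °C) and addition of the amide at −78 °C should give (S)-2-methyl-1-[2,4,6-tris(methoxymethoxy)phenyl]butan-1-one F7. Mild acetal cleavage (HCl, MeOH, 40 °C) then gives 4.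

Further compounds
F1 | step 6 | (S)-1-[4-(tert-butyldimethylsilyloxy)-2,6-dihydroxyphenyl]-2-methylbutan-1-one | CC[C@H](C)C(=O)c1c(O)cc(O[Si](C)(C)C(C)(C)C)cc1O
F2 | step 6 | 3-({6-(tert-butyldimethylsilyloxy)-2,4-dihydroxy-3-[(2S)-2-methylbutanoyl]phenyl}methyl)-6-ethyl-4-hydroxy-5-methyl-2H-pyran-2-one | CCc1oc(=O)c(Cc2c(O)c(C(=O)[C@@H](C)CC)c(O)cc2O[Si](C)(C)C(C)(C)C)c(O)c1C
F3 | step 6 | 3-({5-(tert-butyldimethylsilyloxy)-7-hydroxy-2,2-dimethyl-8-[(2S)-2-methylbutanoyl]-2H-chromen-6-yl}methyl)-6-ethyl-4-hydroxy-5-methyl-2H-pyran-2-one | CCc1oc(=O)c(Cc2c(O[Si](C)(C)C(C)(C)C)c3c(c(C(=O)[C@@H](C)CC)c2O)OC(C)(C)C=C3)c(O)c1C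
F4 | step 5 | (S)-1-(5,7-dihydroxy-2,2-dimethyl-2H-chromen-8-yl)-2-methylbutan-1-one | CC[C@H](C)C(=O)c1c(O)cc(O)c2c1OC(C)(C)C=C2
F5 | step 2 | 1,3,5-tris(methoxymethoxy)benzene | COCOc1cc(OCOC)cc(OCOC)c1
F6 | step 2 | (S)-N-methoxy-N,2-dimethylbutanamide | CC[C@H](C)C(=O)N(C)OC
F7 | step 2 | (S)-2-methyl-1-[2,4,6-tris(methoxymethoxy)phenyl]butan-1-one | CC[C@H](C)C(=O)c1c(OCOC)cc(OCOC)cc1OCOC
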